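**Plan**
- Cuts: (i) the C4–C5 bond of the tridecanone chain (the CH2–CH2 bond α,β to the C3 ketone), giving a furan-bearing terminal alkene and an L-serine-derived diazo ketone; (ii) the furan C2–CH2 and C5–CH2 bonds, back to 3,4-dimethylfuran; (iii) N-acetyl and free OH are masked as Cbz and benzyl ether.
- Enabling feature: the C3 ketone is flanked by an unbranched methylene C4 and a straight (CH2)10 tether to furan C2. C4 can therefore be a diazomethyl carbon on the serine carboxyl (an acceptor once N2 leaves) and C5 the boron-bearing end of a hydroborated vinyl group. The furan ring carries carbon at all four positions and has no ring C–H to interfere.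
- Forward: the furan ring is bought and alkylated twice by α-lithiation (steps 1–2); Z-Ser(Bzl)-OH is turned into its diazo ketone (step 3); hydroboration and a boron-to-carbon alkyl shift join the chain in one pot (step 4); one hydrogenolysis exchanges Cbz for acetyl and frees the hydroxyl (step 5).
- Stereochemistry: the single (S) centre is that of L-serine, whose carboxyl carbon becomes the C3 ketone; no step exposes the α-amino ketone to base.

Key step: step 4

Assumption: 3,4-dimethylfuran and chloroborane–dimethyl sulfide are taken as catalogue reagents, and the tetraalkylfuran is treated as stable to neutral and weakly Lewis-acidic media but not to aqueous mineral acid.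

**Step 1**
Reactants: 1 3,4-dimethylfuran
Product: 3 3,4-dimethyl-2-propylfuran, via 2-lithio-3,4-dimethylfuran 2 (not isolated)
Conditions: n-BuLi (1.05 equiv), THF, 0 °C → rt; then n-PrI, −78 °C → rt
Reagents that add atoms: 1-iodopropane, CCCI
Why: α-Lithiation of the furan (both α-C–H are equivalent, so a single lithio species forms) followed by SN2 alkylation with a reactive primary iodide, i.e. furan α-metalation/alkylation.

**Step 2**
Reactants: 3 3,4-dimethyl-2-propylfuran; 4 9-bromonon-1-ene
Product: 6 3,4-dimethyl-2-(non-8-en-1-yl)-5-propylfuran, via 5-lithio-3,4-dimethyl-2-propylfuran 5 (not isolated)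
Conditions: n-BuLi (1.1 equiv), TMEDA, THF, 0 °C → rt; then 4, DMPU, 0 °C → rt
Reagents that add atoms: none
Why: The only remaining ring C–H (C5, α to oxygen) is lithiated and the furyllithium is alkylated by the primary bromide (α-metalation/SN2 alkylation); the product has no acidic ring hydrogen, so over-alkylation is excluded, and the terminal alkene is inert to n-BuLi here.

**Step 3**
Reactants: 7 N-benzyloxycarbonyl-O-benzyl-L-serine
Product: 9 benzyl N-[(2S)-1-(benzyloxy)-4-diazo-3-oxobutan-2-yl]carbamate, via mixed isobutyl carbonic anhydride 8 (not isolated)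
Conditions: i-BuOCOCl, N-methylmorpholine, THF, −15 °C; then CH2N2, Et2O, −15 °C → rt
Reagents that add atoms: diazomethane, C=[N+]=[N-]
Why: Acylation of diazomethane by the mixed carbonic anhydride of a urethane-protected amino acid (first stage of the Arndt–Eistert sequence) does not pass through an oxazolone, so the (S) centre of L-serine should be retained.

**Step 4**
Reactants: 6 3,4-dimethyl-2-(non-8-en-1-yl)-5-propylfuran (2 equiv); 9 benzyl N-[(2S)-1-(benzyloxy)-4-diazo-3-oxobutan-2-yl]carbamate
Product: 12 benzyl N-[(2S)-1-(benzyloxy)-13-(3,4-dimethyl-5-propylfuran-2-yl)-3-oxotridecan-2-yl]carbamate, via dialkylchloroborane 10 (not isolated), via chloroboron enolate 11 (not isolated)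
Conditions: ClBH2·SMe2 (1.0 equiv), 6 (2.05 equiv), CH2Cl2, 0 °C → rt; then 9 (0.9 equiv), CH2Cl2, −78 → 0 °C; then sat. aq NaHCO3, 0 °C → rt
Reagents that add atoms: none
Why: Monochloroborane adds anti-Markovnikov to the terminal C=C of two molecules of 6 to give 10, whose boron is attacked by the nucleophilic diazo carbon of 9; in the resulting borate one primary alkyl group migrates from boron to that carbon with loss of N2 (1,2-metallate shift), the α-boryl ketone tautomerises to the boron enolate 11, and water protonates it at carbon to give 12. The closest known reaction type is the Hooz alkylation of α-diazo ketones by organoboranes in its dialkylchloroborane form; it unites two donor carbons (the alkyl–boron carbon and the ketone α-carbon), the diazonium leaving group reversing the polarity of the α-carbon. No ring is closed and no stereocentre is created; the existing (S) centre should be preserved because no base is present and the enolate forms only on the side of the former diazo carbon, away from C2. The step needs terminal regioselectivity in the hydroboration and chemoselectivity for the alkene over the furan, secured by a monosubstituted C=C set against a fully substituted aromatic ring. It also needs transfer of the furylnonyl group only, secured because chloride does not migrate and both alkyl groups on boron are identical. Wolff rearrangement is not expected at −78 to 0 °C without light or a transition metal.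

**Step 5**
Reactants: 12 benzyl N-[(2S)-1-(benzyloxy)-13-(3,4-dimethyl-5-propylfuran-2-yl)-3-oxotridecan-2-yl]carbamate
Product: 15 N-[(2S)-13-(3,4-dimethyl-5-propylfuran-2-yl)-1-hydroxy-3-oxotridecan-2-yl]acetamide, via O-benzyl amino ketone 13 (not isolated), via O-benzyl acetamide 14 (not isolated)
Conditions: H2 (1 atm), 10% Pd/C, Ac2O (1.5 equiv), EtOAc–MeOH, rt
Reagents that add atoms: acetic anhydride, CC(=O)OC(C)=O
Why: Catalytic hydrogenolysis cleaves the benzyl carbamate (the carbamic acid loses CO2) and the amine is N-acetylated as it forms, faster than α-amino ketone self-condensation, after which the benzyl ether is hydrogenolysed; the tetrasubstituted furan and the aliphatic ketone should survive Pd/C at 1 atm, and surplus anhydride is consumed by methanol rather than by the primary alcohol.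

**Compound list**
1 | 3,4-dimethylfuran | Cc1cocc1C | starting material
2 | 2-lithio-3,4-dimethylfuran | [Li]c1occ(C)c1C | intermediate
3 | 3,4-dimethyl-2-propylfuran | CCCc1occ(C)c1C | intermediate
4 | 9-bromonon-1-ene | C=CCCCCCCCBr | starting material
5 | 5-lithio-3,4-dimethyl-2-propylfuran | [Li]c1oc(CCC)c(C)c1C | intermediate
6 | 3,4-dimethyl-2-(non-8-en-1-yl)-5-propylfuran | CCCc1oc(CCCCCCCC=C)c(C)c1C | intermediate
7 | N-benzyloxycarbonyl-O-benzyl-L-serine, (2S)-3-(benzyloxy)-2-{[(benzyloxy)carbonyl]amino}propanoic acid | OC(=O)[C@H](COCc1ccccc1)NC(=O)OCc1ccccc1 | starting material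
8 | (2S)-3-(benzyloxy)-2-{[(benzyloxy)carbonyl]amino}propanoic isobutyl carbonic anhydride | CC(C)COC(=O)OC(=O)[C@H](COCc1ccccc1)NC(=O)OCc1ccccc1 | intermediate
9 | benzyl N-[(2S)-1-(benzyloxy)-4-diazo-3-oxobutan-2-yl]carbamate | [N-]=[N+]=CC(=O)[C@H](COCc1ccccc1)NC(=O)OCc1ccccc1 | intermediate
10 | chlorobis[9-(3,4-dimethyl-5-propylfuran-2-yl)nonyl]borane | CCCc1oc(CCCCCCCCCB(Cl)CCCCCCCCCc2oc(CCC)c(C)c2C)c(C)c1C | intermediate
11 | benzyl N-[(2S)-1-(benzyloxy)-3-({chloro[9-(3,4-dimethyl-5-propylfuran-2-yl)nonyl]boranyl}oxy)-13-(3,4-dimethyl-5-propylfuran-2-yl)tridec-3-en-2-yl]carbamate (boron enolate, alkene geometry not defined) | CCCc1oc(CCCCCCCCCC=C(OB(Cl)CCCCCCCCCc2oc(CCC)c(C)c2C)[C@H](COCc2ccccc2)NC(=O)OCc2ccccc2)c(C)c1C | intermediate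
12 | benzyl N-[(2S)-1-(benzyloxy)-13-(3,4-dimethyl-5-propylfuran-2-yl)-3-oxotridecan-2-yl]carbamate | CCCc1oc(CCCCCCCCCCC(=O)[C@H](COCc2ccccc2)NC(=O)OCc2ccccc2)c(C)c1C | intermediate
13 | (2S)-2-amino-1-(benzyloxy)-13-(3,4-dimethyl-5-propylfuran-2-yl)tridecan-3-one | CCCc1oc(CCCCCCCCCCC(=O)[C@@H](N)COCc2ccccc2)c(C)c1C | intermediate
14 | N-[(2S)-1-(benzyloxy)-13-(3,4-dimethyl-5-propylfuran-2-yl)-3-oxotridecan-2-yl]acetamide | CCCc1oc(CCCCCCCCCCC(=O)[C@H](COCc2ccccc2)NC(C)=O)c(C)c1C | intermediate
15 | N-[(2S)-13-(3,4-dimethyl-5-propylfuran-2-yl)-1-hydroxy-3-oxotridecan-2-yl]acetamide | CCCc1oc(CCCCCCCCCCC(=O)[C@H](CO)NC(C)=O)c(C)c1C | target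

**Totals**
Total steps: 5. Longest linear sequence: 4 (steps 1, 2, 4, 5).

**Steps most likely to fail**

Step 4. The Lewis-acidic chloroborane may strip nitrogen from the diazo ketone without transferring the alkyl group (capture of the carbon by chloride or by the carbamate oxygen), or alkyl transfer may stall after partial conversion. The fallback forms the same C4–C5 bond as a C=C by olefin metathesis; it sets out from 3 and 7 and comes back at 15. The lithiofuran 5, made from 3 as in step 2, is alkylated with 10-bromodec-1-ene to give 2-(dec-9-en-1-yl)-3,4-dimethyl-5-propylfuran F1. The mixed anhydride 8, made from 7 as in step 3, is treated with N,O-dimethylhydroxylamine hydrochloride and N-methylmorpholine to give the Weinreb amide benzyl N-[(2S)-3-(benzyloxy)-1-[methoxy(methyl)amino]-1-oxopropan-2-yl]carbamate F2. Vinylmagnesium bromide (THF, −78 → 0 °C, cold acidic quench) converts it into the vinyl ketone benzyl N-[(2S)-1-(benzyloxy)-3-oxopent-4-en-2-yl]carbamate F3. Cross-metathesis of F1 with F3 (second-generation Grubbs catalyst, CH2Cl2, 40 °C) should give the enone benzyl N-[(2S,4E)-1-(benzyloxy)-13-(3,4-dimethyl-5-propylfuran-2-yl)-3-oxotridec-4-en-2-yl]carbamate F4. The conditions of step 5 then saturate the C=C while exchanging Cbz for acetyl and cleaving the benzyl ether, giving 15.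

Step 5. Hydrogenolysis of the alkyl benzyl ether may be slow, so that long exposure begins to saturate the furan ring or lets the freed hydroxyl be acetylated. The fallback removes both benzyl-type groups without hydrogen; it sets out from 12 and comes back at 15. BCl3 with pentamethylbenzene as cation scavenger (CH2Cl2, −78 → −20 °C, methanol quench) cleaves the carbamate and the ether to give (2S)-2-amino-13-(3,4-dimethyl-5-propylfuran-2-yl)-1-hydroxytridecan-3-one hydrochloride F5, kept as the salt to prevent self-condensation. Acetic anhydride with NaHCO3 in THF–water at 0 °C then acetylates nitrogen selectively to give 15.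

Step 2. SN2 attack of the hindered 5-lithiofuran on the unactivated bromide may be slow, with E2 elimination of the bromide and protonation back to 3 competing. The fallback replaces alkylation by acylation and deoxygenation; it sets out from 3 and comes back at 6. Compound 3 is acylated at its free α-position with non-8-enoic acid and trifluoroacetic anhydride (CH2Cl2, 0 °C, Friedel–Crafts acylation through the mixed anhydride) to give 1-(3,4-dimethyl-5-propylfuran-2-yl)non-8-en-1-one F6. Hydrazine hydrate converts it into the hydrazone 1-(3,4-dimethyl-5-propylfuran-2-yl)non-8-en-1-one hydrazone F7, which KOH in diethylene glycol at about 190 °C under nitrogen reduces to 6 (Wolff–Kishner reduction).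

**Further compounds**
F1 | step 4 | 2-(dec-9-en-1-yl)-3,4-dimethyl-5-propylfuran | CCCc1oc(CCCCCCCCC=C)c(C)c1C
F2 | step 4 | benzyl N-[(2S)-3-(benzyloxy)-1-[methoxy(methyl)amino]-1-oxopropan-2-yl]carbamate | CON(C)C(=O)[C@H](COCc1ccccc1)NC(=O)OCc1ccccc1
F3 | step 4 | benzyl N-[(2S)-1-(benzyloxy)-3-oxopent-4-en-2-yl]carbamate | C=CC(=O)[C@H](COCc1ccccc1)NC(=O)OCc1ccccc1
F4 | step 4 | benzyl N-[(2S,4E)-1-(benzyloxy)-13-(3,4-dimethyl-5-propylfuran-2-yl)-3-oxotridec-4-en-2-yl]carbamate | CCCc1oc(CCCCCCCC/C=C/C(=O)[C@H](COCc2ccccc2)NC(=O)OCc2ccccc2)c(C)c1C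
F5 | step 5 | (2S)-2-amino-13-(3,4-dimethyl-5-propylfuran-2-yl)-1-hydroxytridecan-3-one hydrochloride | CCCc1oc(CCCCCCCCCCC(=O)[C@@H](N)CO)c(C)c1C.Cl
F6 | step 2 | 1-(3,4-dimethyl-5-propylfuran-2-yl)non-8-en-1-one | CCCc1oc(C(=O)CCCCCCC=C)c(C)c1C
F7 | step 2 | 1-(3,4-dimethyl-5-propylfuran-2-yl)non-8-en-1-one hydrazone | CCCc1oc(C(=NN)CCCCCCC=C)c(C)c1C
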